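**Retrosynthetic overview**
1. Pyran ring (formed last): cut C4–C4a and O1–C8a together. This gives an α-iodo-β-methoxy dienone, whose ring carbon acts as the electrophile (an enolonium equivalent), and a cyclic (R,Z)-γ-oxido-alkenylboron reagent (a homoenolate-type donor). Suzuki union is followed by displacement of methoxide by the tertiary alkoxide, so C2 arrives intact from (R)-dehydrolinalool.
2. Iodo dienone ⇐ iodination ⇐ alkylative dearomatisation (2 MeI) of the 4-O-methyl acylphloroglucinol ⇐ Friedel–Crafts acylation of phloroglucinol with (R)-2-methylbutanoic acid (side-chain stereocentre bought).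
3. Boron reagent ⇐ trans-hydroboration of (R)-dehydrolinalool ⇐ epoxy chloride fragmentation ⇐ Sharpless epoxidation of geraniol (sets C2).
4. Ring order: the carbocycle is the phloroglucinol ring (dearomatised, never built); the pyran ring is closed in the final step.

Assumption: (R)-2-methylbutanoic acid of ≥98% ee is a catalogue compound; the target is handled as the enol tautomer written in the SMILES.

**Step 1**
Reactants: 1 (R)-2-methylbutanoic acid; 2 phloroglucinol (benzene-1,3,5-triol)
Product: 4 (2R)-2-methyl-1-(2,4,6-trihydroxyphenyl)butan-1-one, via (R)-2-methylbutanoyl chloride 3 (not isolated)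
Conditions: (COCl)2 (1.1 equiv), cat. DMF, DCM, 0 °C to rt, concentrate; then 2, AlCl3 (4 equiv), PhNO2/DCM, 0 °C to rt, 16 h; ice/1 M HCl
Reagents that add atoms: oxalyl chloride, ClC(=O)C(=O)Cl (its chlorine is in 3 only)
Why: Friedel–Crafts C-acylation of the very electron-rich triol stops at the mono-ketone (the aluminium-chelated product is deactivated), and keeping the reaction at or below rt limits enolisation of the α-stereocentre (ee checked by chiral HPLC).

**Step 2**
Reactants: 4 (2R)-2-methyl-1-(2,4,6-trihydroxyphenyl)butan-1-one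
Product: 5 (2R)-1-(2,6-dihydroxy-4-methoxyphenyl)-2-methylbutan-1-one
Conditions: Me2SO4 (1.05 equiv), K2CO3 (1.1 equiv), acetone, rt to 40 °C
Reagents that add atoms: dimethyl sulfate, COS(=O)(=O)OC
Why: Williamson O-methylation is selective for the 4-OH, which is para to the carbonyl, the most acidic and the only hydroxyl not tied up in a hydrogen bond to the ketone.

**Step 3**
Reactants: 5 (2R)-1-(2,6-dihydroxy-4-methoxyphenyl)-2-methylbutan-1-one
Product: 7 3-hydroxy-5-methoxy-6,6-dimethyl-2-[(2R)-2-methylbutanoyl]cyclohexa-2,4-dien-1-one, via mono-C-methyl ketone 6 (not isolated)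
Conditions: NaOMe (3 equiv), MeI (2.3 equiv), MeOH, 0 °C to rt
Reagents that add atoms: iodomethane, CI
Why: Alkylative dearomatisation, in which the phenoxide is C-methylated twice at the carbon between OH and OMe because the second methylation gives a conjugated β-triketone/vinylogous ester (the substitution pattern of natural methoxy β-triketones such as agglomerone), while the polyanion protects the side-chain α-CH from enolisation.

**Step 4**
Reactants: 7 3-hydroxy-5-methoxy-6,6-dimethyl-2-[(2R)-2-methylbutanoyl]cyclohexa-2,4-dien-1-one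
Product: 8 3-hydroxy-4-iodo-5-methoxy-6,6-dimethyl-2-[(2R)-2-methylbutanoyl]cyclohexa-2,4-dien-1-one
Conditions: NIS (1.05 equiv), MeCN, 0 °C, dark
Reagents that add atoms: N-iodosuccinimide, O=C1CCC(=O)N1I
Why: Electrophilic iodination at the only ring CH (the α-carbon of the vinylogous ester) gives an α-iodo enone in which this normally nucleophilic carbon has become the electrophile (an enolonium equivalent).

**Step 5**
Reactants: 9 geraniol ((2E)-3,7-dimethylocta-2,6-dien-1-ol)
Product: 10 [(2R,3R)-3-methyl-3-(4-methylpent-3-en-1-yl)oxiran-2-yl]methanol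
Conditions: Ti(OiPr)4 (5 mol %), D-(−)-diethyl tartrate (7.5 mol %), t-BuOOH (2 equiv, decane), 4 Å MS, DCM, −20 °C
Reagents that add atoms: tert-butyl hydroperoxide, CC(C)(C)OO
Why: Sharpless asymmetric epoxidation epoxidises only the allylic alkene, and the D-(−)-tartrate catalyst gives the (2R,3R) epoxide (about 95% ee), whose quaternary carbon becomes C2 of the chromene.

**Step 6**
Reactants: 10 [(2R,3R)-3-methyl-3-(4-methylpent-3-en-1-yl)oxiran-2-yl]methanol
Product: 11 (2R,3S)-3-(chloromethyl)-2-methyl-2-(4-methylpent-3-en-1-yl)oxirane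
Conditions: PPh3 (1.3 equiv), CCl4, NaHCO3, reflux
Reagents that add atoms: tetrachloromethane, ClC(Cl)(Cl)Cl
Why: Appel reaction, an SN2 displacement at the primary carbinol through the alkoxyphosphonium ion, leaves both epoxide carbons untouched (the CH descriptor changes only because CH2Cl outranks the ring carbon).

**Step 7**
Reactants: 11 (2R,3S)-3-(chloromethyl)-2-methyl-2-(4-methylpent-3-en-1-yl)oxirane
Product: 12 (3R)-3,7-dimethyloct-6-en-1-yn-3-ol ((R)-dehydrolinalool)
Conditions: n-BuLi (3.3 equiv), THF, −40 to −20 °C; then H2O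
Reagents that add atoms: none
Why: Base-induced fragmentation of a 2,3-epoxy chloride to a propargylic alcohol (Yadav–Takano type double elimination) works by metalation next to chlorine, opening of the epoxide at the CH carbon and loss of LiCl, so the C–O bond of the quaternary carbon is never broken and its (R) configuration is kept.

**Step 8**
Reactants: 12 (3R)-3,7-dimethyloct-6-en-1-yn-3-ol
Product: 14 (5R)-5-methyl-5-(4-methylpent-3-en-1-yl)-1,2-oxaborol-2(5H)-ol, via bis-boryl Z-alkene 13 (not isolated)
Conditions: HBpin (2.2 equiv), Et3N (2 equiv), cyclohexane, rt, 1 h; then [Rh(cod)Cl]2 (1.5 mol %), P(i-Pr)3 (6 mol %), rt; H2O/THF work-up, silica gel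
Reagents that add atoms: pinacolborane, CC1(C)OBOC1(C)C; water, O
Why: Rhodium-vinylidene trans-hydroboration of a terminal alkyne (Miyaura conditions), after O-borylation in the flask, puts boron cis to the carbinol carbon, and on hydrolysis the cis hydroxyl closes onto boron and locks the Z geometry in a five-membered oxaborole without touching the stereocentre.

**Step 9**
Reactants: 8 3-hydroxy-4-iodo-5-methoxy-6,6-dimethyl-2-[(2R)-2-methylbutanoyl]cyclohexa-2,4-dien-1-one; 14 (5R)-5-methyl-5-(4-methylpent-3-en-1-yl)-1,2-oxaborol-2(5H)-ol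
Product: 16 (2R)-5-hydroxy-2,8,8-trimethyl-6-[(2R)-2-methylbutanoyl]-2-(4-methylpent-3-en-1-yl)-2H-chromen-7(8H)-one, via Z-dienyl carbinol 15 (not isolated)
Conditions: Pd(dppf)Cl2 (5 mol %), K3PO4 (4 equiv), THF/H2O 10:1, Ar, dark, 40 °C; then 55 °C until 15 is consumed; cold pH 4 buffer
Reagents that add atoms: none
Why: Proposed new method: zerovalent palladium inserts into the C–I bond of 8 and couples it with the Z-alkenylboron 14 with retention of geometry, joining two carbons that are both nucleophilic in their parent compounds (the enol CH of 7 and the alkyne CH of 12), and in 15 the tertiary alkoxide is held next to the β-carbon of the vinylogous ester and closes the pyran by conjugate addition–elimination of methoxide, so the carbinol C–O bond is never broken and the (R) centre of 12 becomes C2 unchanged, while the enolate oxygen on the other flank carries no leaving group and cannot compete; the closest known reactions are the Suzuki–Miyaura coupling of α-iodo enones with alkenylboron reagents and the base-mediated alkoxy exchange of β-alkoxy enones.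

**Compound list**
1 | (R)-2-methylbutanoic acid | CC[C@@H](C)C(=O)O | starting material
2 | phloroglucinol (benzene-1,3,5-triol) | Oc1cc(O)cc(O)c1 | starting material
3 | (R)-2-methylbutanoyl chloride | CC[C@@H](C)C(=O)Cl | intermediate
4 | (2R)-2-methyl-1-(2,4,6-trihydroxyphenyl)butan-1-one | CC[C@@H](C)C(=O)c1c(O)cc(O)cc1O | intermediate
5 | (2R)-1-(2,6-dihydroxy-4-methoxyphenyl)-2-methylbutan-1-one | CC[C@@H](C)C(=O)c1c(O)cc(OC)cc1O | intermediate
6 | (2R)-1-(2,6-dihydroxy-4-methoxy-3-methylphenyl)-2-methylbutan-1-one | CC[C@@H](C)C(=O)c1c(O)cc(OC)c(C)c1O | intermediate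
7 | 3-hydroxy-5-methoxy-6,6-dimethyl-2-[(2R)-2-methylbutanoyl]cyclohexa-2,4-dien-1-one | CC[C@@H](C)C(=O)C1=C(O)C=C(OC)C(C)(C)C1=O | intermediate
8 | 3-hydroxy-4-iodo-5-methoxy-6,6-dimethyl-2-[(2R)-2-methylbutanoyl]cyclohexa-2,4-dien-1-one | CC[C@@H](C)C(=O)C1=C(O)C(I)=C(OC)C(C)(C)C1=O | intermediate
9 | geraniol, (2E)-3,7-dimethylocta-2,6-dien-1-ol | CC(C)=CCC/C(C)=C/CO | starting material
10 | [(2R,3R)-3-methyl-3-(4-methylpent-3-en-1-yl)oxiran-2-yl]methanol | OC[C@H]1O[C@]1(C)CCC=C(C)C | intermediate
11 | (2R,3S)-3-(chloromethyl)-2-methyl-2-(4-methylpent-3-en-1-yl)oxirane | ClC[C@H]1O[C@]1(C)CCC=C(C)C | intermediate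
12 | (3R)-3,7-dimethyloct-6-en-1-yn-3-ol | O[C@](C)(CCC=C(C)C)C#C | intermediate
13 | 2-[(1Z,3R)-3,7-dimethyl-3-[(4,4,5,5-tetramethyl-1,3,2-dioxaborolan-2-yl)oxy]octa-1,6-dien-1-yl]-4,4,5,5-tetramethyl-1,3,2-dioxaborolane | CC1(C)OB(O[C@](C)(CCC=C(C)C)/C=C\B2OC(C)(C)C(C)(C)O2)OC1(C)C | intermediate
14 | (5R)-5-methyl-5-(4-methylpent-3-en-1-yl)-1,2-oxaborol-2(5H)-ol | OB1O[C@](C)(CCC=C(C)C)C=C1 | intermediate
15 | 3-hydroxy-4-[(1Z,3R)-3-hydroxy-3,7-dimethylocta-1,6-dien-1-yl]-5-methoxy-6,6-dimethyl-2-[(2R)-2-methylbutanoyl]cyclohexa-2,4-dien-1-one | CC[C@@H](C)C(=O)C1=C(O)C(/C=C\[C@@](O)(C)CCC=C(C)C)=C(OC)C(C)(C)C1=O | intermediate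
16 | (2R)-5-hydroxy-2,8,8-trimethyl-6-[(2R)-2-methylbutanoyl]-2-(4-methylpent-3-en-1-yl)-2H-chromen-7(8H)-one | CC[C@@H](C)C(=O)C1=C(O)C2=C(O[C@](C)(CCC=C(C)C)C=C2)C(C)(C)C1=O | target

**Totals**
Total step count: 9. Longest linear sequence: 5 steps (1, 2, 3, 4, 9; the boron branch 5, 6, 7, 8, 9 is equally long).

**Steps most likely to fail**

Step 9. The Suzuki coupling is hindered on both flanks, and the ring closure has to occur on an anionic triketone; 15 must not meet acid before it has closed, because its dienylic tertiary alcohol would ionise and racemise C2. The fallback sets out from 8 and the alkyne 12. Sonogashira coupling (Pd(PPh3)2Cl2, CuI, i-Pr2NH, THF, rt) gives the enynol 3-hydroxy-4-[(3R)-3-hydroxy-3,7-dimethyloct-6-en-1-yn-1-yl]-5-methoxy-6,6-dimethyl-2-[(2R)-2-methylbutanoyl]cyclohexa-2,4-dien-1-one F1. Cis-semihydrogenation (H2, Pd/CaCO3 poisoned with Pb(OAc)2, quinoline, EtOAc) then comes back to the route at 15, which is closed to 16 with K3PO4 as in step 9.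

Step 8. The trans-hydroboration has to tolerate a bulky, O-borylated tertiary propargylic centre and must give high Z selectivity. The fallback sets out from 12. Trans-hydroalumination with NaAlH2(OCH2CH2OMe)2 (THF, 0 °C, EtOAc quench) and iodination (I2, −78 °C) give (1Z,3R)-1-iodo-3,7-dimethylocta-1,6-dien-3-ol F2. Deprotonation (n-BuLi, 1 equiv), iodine–lithium exchange (t-BuLi, 2 equiv, −78 °C), B(OMe)3 and aqueous HCl then come back to the route at 14.

Step 3. Geminal methylation competes with methylation at the second free ring carbon and with a third methylation. The fallback sets out from 4. C-dimethylation first (NaOMe, MeI, MeOH, the classical filicinic acid formation) gives the acylfilicinic acid 3,5-dihydroxy-6,6-dimethyl-2-[(2R)-2-methylbutanoyl]cyclohexa-2,4-dien-1-one F3. O-methylation of its free, non-chelated enol with TMSCHN2 (toluene/MeOH, 0 °C) and chromatographic removal of the isomeric enol ether then come back to the route at 7.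

**Further compounds**
F1 | step 9 | 3-hydroxy-4-[(3R)-3-hydroxy-3,7-dimethyloct-6-en-1-yn-1-yl]-5-methoxy-6,6-dimethyl-2-[(2R)-2-methylbutanoyl]cyclohexa-2,4-dien-1-one | CC[C@@H](C)C(=O)C1=C(O)C(C#C[C@@](O)(C)CCC=C(C)C)=C(OC)C(C)(C)C1=O
F2 | step 8 | (1Z,3R)-1-iodo-3,7-dimethylocta-1,6-dien-3-ol | I/C=C\[C@@](O)(C)CCC=C(C)C
F3 | step 3 | 3,5-dihydroxy-6,6-dimethyl-2-[(2R)-2-methylbutanoyl]cyclohexa-2,4-dien-1-one | CC[C@@H](C)C(=O)C1=C(O)C=C(O)C(C)(C)C1=O
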